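**Plan**

- Cuts, in retrosynthetic order: the ester C–OMe bond (the target is a methanol-opened aryl lactone); then the benzylic C–CH2 bond and the O7–acyl bond of that 4-propyl-3,4-dihydrocoumarin (ortho-quinone methide plus Meldrum's acid); then C8–CH (butanal), O1–C2 (Mitsunobu closure), C2–C3 (aldol with acetaldehyde) and C6–prenyl (para-Claisen–Cope shift).
- Enabling feature: on the hexasubstituted benzene ring the 7-OH and the C8 carbon carrying CH(propyl)CH2CO2Me are ortho neighbours. Phenol and ester are therefore a ring-opened lactone, and the benzylic carbon can be the exocyclic carbon of a quinone methide running O7=C7–C8=CH.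
- Forward order: the benzene ring is bought as trihydroxypropiophenone; prenyl is moved to the carbon between two MOM ethers; the chromanone ring is closed by aldol and Mitsunobu etherification; the lactone ring is closed in the key step and opened with methanol.
- Stereochemistry: C2 (S) comes from the (3R) carbinol of a reagent-controlled syn boron aldol, inverted in the Mitsunobu closure. C3 (S) comes from the same aldol and is also the thermodynamic trans position. The benzylic (S) centre comes from a cinchona squaramide catalyst acting on the planar methide.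

Key step: step 10

Assumption: the sense of induction written for (−)-Ipc2BOTf (step 5) is taken by analogy with simpler substrates; if a test run (Mosher ester, chiral HPLC) shows the opposite centre, the enantiomeric borane is used and nothing else changes. For the squaramide (step 10), a test run (chiral HPLC) settles the choice of pseudoenantiomer.

**Route**

Step 1
Reactants: 1 1-(2,4,6-trihydroxyphenyl)propan-1-one
Product: 2 1-[2-hydroxy-4,6-bis(methoxymethoxy)phenyl]propan-1-one
Conditions: MOMCl (2.2 equiv), i-Pr2NEt, CH2Cl2, 0 °C to rt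
Reagents that add atoms: chloromethyl methyl ether, COCCl
Why: O-alkylation (MOM protection) takes the 4-OH and one ortho OH, while the remaining ortho OH is held in a hydrogen bond to the ketone and should stay free at this stoichiometry.

Step 2
Reactants: 2 1-[2-hydroxy-4,6-bis(methoxymethoxy)phenyl]propan-1-one; 3 3-methylbut-2-en-1-ol (prenol)
Product: 4 1-[2,4-bis(methoxymethoxy)-6-(3-methylbut-2-en-1-yloxy)phenyl]propan-1-one
Conditions: PPh3, diisopropyl azodicarboxylate, THF, 0 °C to rt
Reagents that add atoms: none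
Why: Mitsunobu etherification of the chelated phenol with the primary allylic alcohol should give the aryl prenyl ether by SN2 at CH2 without allylic transposition.

Step 3
Reactants: 4 1-[2,4-bis(methoxymethoxy)-6-(3-methylbut-2-en-1-yloxy)phenyl]propan-1-one
Product: 7 1-[6-hydroxy-2,4-bis(methoxymethoxy)-3-(3-methylbut-2-en-1-yl)phenyl]propan-1-one, via ortho-dienone 5 (not isolated), via para-dienone 6 (not isolated)
Conditions: N,N-diethylaniline, 200 °C, sealed tube
Reagents that add atoms: none
Why: Aromatic Claisen rearrangement to the free ortho carbon gives dienone 5, whose crowded 1,1-dimethylallyl group moves on by Cope rearrangement to the para carbon between the two MOM ethers (para-Claisen–Cope), and tautomerisation of 6 restores the arene and frees the phenol that later becomes the ring oxygen.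

Step 4
Reactants: 7 1-[6-hydroxy-2,4-bis(methoxymethoxy)-3-(3-methylbut-2-en-1-yl)phenyl]propan-1-one
Product: 8 1-[6-(tert-butyldimethylsilyloxy)-2,4-bis(methoxymethoxy)-3-(3-methylbut-2-en-1-yl)phenyl]propan-1-one
Conditions: TBSCl, imidazole, DMF, rt to 40 °C
Reagents that add atoms: tert-butyldimethylsilyl chloride, CC(C)(C)[Si](C)(C)Cl
Why: Silylation masks the acidic phenol so that the boron triflate and amine of the next step act only on the ethyl ketone.

Step 5
Reactants: 8 1-[6-(tert-butyldimethylsilyloxy)-2,4-bis(methoxymethoxy)-3-(3-methylbut-2-en-1-yl)phenyl]propan-1-one; 9 acetaldehyde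
Product: 12 (2S,3R)-1-[6-(tert-butyldimethylsilyloxy)-2,4-bis(methoxymethoxy)-3-(3-methylbut-2-en-1-yl)phenyl]-3-hydroxy-2-methylbutan-1-one, via boron enolate 10 (not isolated), via boron aldolate 11 (not isolated)
Conditions: (−)-Ipc2BOTf, i-Pr2NEt, CH2Cl2, −78 °C; 9, −78 to −20 °C; H2O2, MeOH, pH 7 buffer (NaH2PO4/Na2HPO4), 0 °C
Reagents that add atoms: none
Why: Paterson boron aldol: the triflate and hindered amine give the (Z)-enol borinate 10, which adds to acetaldehyde through a chair Zimmerman–Traxler transition state (hence syn), the isopinocampheyl ligands selecting the aldehyde face that gives the (3R) carbinol and so the (2S,3R) aldol, and oxidative work-up releases the alcohol from 11.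

Step 6
Reactants: 12 (2S,3R)-1-[6-(tert-butyldimethylsilyloxy)-2,4-bis(methoxymethoxy)-3-(3-methylbut-2-en-1-yl)phenyl]-3-hydroxy-2-methylbutan-1-one
Product: 13 (2S,3R)-3-hydroxy-1-[6-hydroxy-2,4-bis(methoxymethoxy)-3-(3-methylbut-2-en-1-yl)phenyl]-2-methylbutan-1-one
Conditions: Bu4NF, AcOH, THF, 0 °C
Reagents that add atoms: none
Why: Fluoride cleaves the aryl silyl ether far faster than it touches the MOM ethers, and the acetic acid buffer keeps the β-hydroxy ketone from retro-aldol cleavage or epimerisation.

Step 7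
Reactants: 13 (2S,3R)-3-hydroxy-1-[6-hydroxy-2,4-bis(methoxymethoxy)-3-(3-methylbut-2-en-1-yl)phenyl]-2-methylbutan-1-one
Product: 14 (2S,3S)-5,7-bis(methoxymethoxy)-2,3-dimethyl-6-(3-methylbut-2-en-1-yl)chroman-4-one
Conditions: PPh3, diisopropyl azodicarboxylate, THF, 0 °C to rt
Reagents that add atoms: none
Why: Intramolecular Mitsunobu etherification: the phenol displaces the activated (3R) carbinol oxygen by SN2 (6-exo-tet) with inversion to give C2 (S), while the untouched α-centre becomes C3 (S), which is the trans-2,3-dimethyl ring.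

Step 8
Reactants: 14 (2S,3S)-5,7-bis(methoxymethoxy)-2,3-dimethyl-6-(3-methylbut-2-en-1-yl)chroman-4-one
Product: 15 (2S,3S)-5,7-dihydroxy-2,3-dimethyl-6-(3-methylbut-2-en-1-yl)chroman-4-one
Conditions: 3 M aq HCl, MeOH, 45 °C
Reagents that add atoms: none
Why: Acid-catalysed acetal exchange with methanol removes both MOM groups under conditions a prenyl group flanked by phenols tolerates, and any cis C3 epimer carried from step 7 should equilibrate to trans through the enol.

Step 9
Reactants: 15 (2S,3S)-5,7-dihydroxy-2,3-dimethyl-6-(3-methylbut-2-en-1-yl)chroman-4-one; 16 butanal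
Product: 17 (2S,3S)-5,7-dihydroxy-2,3-dimethyl-6-(3-methylbut-2-en-1-yl)-8-[1-(4-methylphenylsulfonyl)butyl]chroman-4-one (both benzylic epimers)
Conditions: p-TolSO2H (1.5 equiv), 16 (1.5 equiv), MgSO4, CH2Cl2, rt
Reagents that add atoms: p-toluenesulfinic acid, Cc1ccc(cc1)S(=O)O
Why: Three-component sulfonylalkylation (Mannich-type hydroxyalkylation of the phloroglucinol ring, then capture of the benzylic cation by sulfinate sulfur) can only occur at C8, the one unsubstituted ring carbon, and the unselective benzylic centre does not matter because it is erased at the methide stage.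

Step 10
Reactants: 17 (2S,3S)-5,7-dihydroxy-2,3-dimethyl-6-(3-methylbut-2-en-1-yl)-8-[1-(4-methylphenylsulfonyl)butyl]chroman-4-one; 18 2,2-dimethyl-1,3-dioxane-4,6-dione (Meldrum's acid)
Product: 22 (2S,3S,10S)-5-hydroxy-2,3-dimethyl-6-(3-methylbut-2-en-1-yl)-10-propyl-2,3,9,10-tetrahydro-4H,8H-pyrano[2,3-f]chromene-4,8-dione, via ortho-quinone methide 19 (not isolated), via Meldrum's acid adduct 20 (not isolated), via lactone acid 21 (not isolated)
Conditions: 18 (1.5 equiv), the N-[3,5-bis(trifluoromethyl)phenyl]squaramide of 9-amino-9-deoxy-epi-quinidine or of 9-amino-9-deoxy-epi-quinine (10 mol %, pseudoenantiomer chosen for the 10S lactone), 5% aq NaHCO3, CH2Cl2, 0 °C; then pH 4 (NaH2PO4), organic layer, toluene, 85 °C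
Reagents that add atoms: none
Why: Bicarbonate ionises the 7-OH (the most acidic phenol, para to the C4 carbonyl through C4a) and sulfinate leaves to give methide 19 (C7=O, C8=CH–propyl); the squaramide N–H groups bind the C7 carbonyl while the protonated quinuclidine carries the Meldrum's acid anion, which adds to the exocyclic carbon with rearomatisation to give 20. After acidification, heating lets the 7-OH attack a Meldrum's carbonyl (6-exo-trig acyl substitution), acetone is lost, and the malonic half-ester 21 decarboxylates to lactone 22. The closest known reaction type is the cinchona amine-squaramide catalysed addition of Meldrum's acid to ortho-quinone methides released by mild base from 2-(1-sulfonylalkyl)phenols, followed by lactonisation and decarboxylation to 4-substituted 3,4-dihydrocoumarins. The new benzylic centre (S) is set by the catalyst's discrimination between the two faces of the planar methide, through which both epimers of 17 converge, and the remote C2 and C3 centres should have little say. The step needs that facial selectivity plus a single site and direction of methide formation: C8 is the only open ring carbon, O1 is an ether so the methide can only form toward O7, and the 5-OH is tied up in its hydrogen bond to the C4 ketone. The three ring oxygens should stabilise 19 enough for addition at 0 °C to outrun the 1,5-hydrogen shift to the butenyl phenol.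

Step 11
Reactants: 22 (2S,3S,10S)-5-hydroxy-2,3-dimethyl-6-(3-methylbut-2-en-1-yl)-10-propyl-2,3,9,10-tetrahydro-4H,8H-pyrano[2,3-f]chromene-4,8-dione
Product: 23 methyl (3S)-3-[(2S,3S)-5,7-dihydroxy-2,3-dimethyl-6-(3-methylbut-2-en-1-yl)-4-oxochroman-8-yl]hexanoate
Conditions: HCl (0.2 M in MeOH), rt; solid NaHCO3 at 0 °C before concentration
Reagents that add atoms: methanol, CO
Why: Acid-catalysed transesterification opens the aryl ester in a large excess of methanol to release the methyl ester and the 7-OH without touching any stereocentre, and neutralising before concentration should prevent relactonisation.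

**Compound list**

1 | 1-(2,4,6-trihydroxyphenyl)propan-1-one | CCC(=O)c1c(O)cc(O)cc1O | starting material
2 | 1-[2-hydroxy-4,6-bis(methoxymethoxy)phenyl]propan-1-one | CCC(=O)c1c(O)cc(OCOC)cc1OCOC | intermediate
3 | 3-methylbut-2-en-1-ol (prenol) | CC(C)=CCO | starting material
4 | 1-[2,4-bis(methoxymethoxy)-6-(3-methylbut-2-en-1-yloxy)phenyl]propan-1-one | CCC(=O)c1c(OCC=C(C)C)cc(OCOC)cc1OCOC | intermediate
5 | ortho-dienone: 3,5-bis(methoxymethoxy)-6-(2-methylbut-3-en-2-yl)-2-propanoylcyclohexa-2,4-dien-1-one | CCC(=O)C1=C(OCOC)C=C(OCOC)C(C(C)(C)C=C)C1=O | intermediate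
6 | para-dienone: 3,5-bis(methoxymethoxy)-4-(3-methylbut-2-en-1-yl)-2-propanoylcyclohexa-2,5-dien-1-one | CCC(=O)C1=C(OCOC)C(CC=C(C)C)C(OCOC)=CC1=O | intermediate
7 | 1-[6-hydroxy-2,4-bis(methoxymethoxy)-3-(3-methylbut-2-en-1-yl)phenyl]propan-1-one | CCC(=O)c1c(O)cc(OCOC)c(CC=C(C)C)c1OCOC | intermediate
8 | 1-[6-(tert-butyldimethylsilyloxy)-2,4-bis(methoxymethoxy)-3-(3-methylbut-2-en-1-yl)phenyl]propan-1-one | CCC(=O)c1c(O[Si](C)(C)C(C)(C)C)cc(OCOC)c(CC=C(C)C)c1OCOC | intermediate
9 | acetaldehyde | CC=O | starting material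
10 | boron enolate: (Z)-enol diisopinocampheylborinate of 8 | C/C=C(\OB([C@@H]1C[C@@H]2C[C@H]([C@H]1C)C2(C)C)[C@@H]1C[C@@H]2C[C@H]([C@H]1C)C2(C)C)c1c(O[Si](C)(C)C(C)(C)C)cc(OCOC)c(CC=C(C)C)c1OCOC | intermediate
11 | boron aldolate: O-diisopinocampheylboryl derivative of 12 | C[C@@H](OB([C@@H]1C[C@@H]2C[C@H]([C@H]1C)C2(C)C)[C@@H]1C[C@@H]2C[C@H]([C@H]1C)C2(C)C)[C@H](C)C(=O)c1c(O[Si](C)(C)C(C)(C)C)cc(OCOC)c(CC=C(C)C)c1OCOC | intermediate
12 | (2S,3R)-1-[6-(tert-butyldimethylsilyloxy)-2,4-bis(methoxymethoxy)-3-(3-methylbut-2-en-1-yl)phenyl]-3-hydroxy-2-methylbutan-1-one | C[C@@H](O)[C@H](C)C(=O)c1c(O[Si](C)(C)C(C)(C)C)cc(OCOC)c(CC=C(C)C)c1OCOC | intermediate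
13 | (2S,3R)-3-hydroxy-1-[6-hydroxy-2,4-bis(methoxymethoxy)-3-(3-methylbut-2-en-1-yl)phenyl]-2-methylbutan-1-one | C[C@@H](O)[C@H](C)C(=O)c1c(O)cc(OCOC)c(CC=C(C)C)c1OCOC | intermediate
14 | (2S,3S)-5,7-bis(methoxymethoxy)-2,3-dimethyl-6-(3-methylbut-2-en-1-yl)chroman-4-one | O=C1c2c(OCOC)c(CC=C(C)C)c(OCOC)cc2O[C@@H](C)[C@@H]1C | intermediate
15 | (2S,3S)-5,7-dihydroxy-2,3-dimethyl-6-(3-methylbut-2-en-1-yl)chroman-4-one | O=C1c2c(O)c(CC=C(C)C)c(O)cc2O[C@@H](C)[C@@H]1C | intermediate
16 | butanal | CCCC=O | starting material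
17 | (2S,3S)-5,7-dihydroxy-2,3-dimethyl-6-(3-methylbut-2-en-1-yl)-8-[1-(4-methylphenylsulfonyl)butyl]chroman-4-one, both benzylic epimers | CCCC(c1c(O)c(CC=C(C)C)c(O)c2c1O[C@@H](C)[C@H](C)C2=O)S(=O)(=O)c1ccc(C)cc1 | intermediate
18 | 2,2-dimethyl-1,3-dioxane-4,6-dione (Meldrum's acid) | CC1(C)OC(=O)CC(=O)O1 | starting material
19 | ortho-quinone methide: (2S,3S)-8-butylidene-5-hydroxy-2,3-dimethyl-6-(3-methylbut-2-en-1-yl)-2,3-dihydro-4H-chromene-4,7(8H)-dione | CCCC=C1C(=O)C(CC=C(C)C)=C(O)C2=C1O[C@@H](C)[C@H](C)C2=O | intermediate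
20 | Meldrum's acid adduct: 5-[(1S)-1-[(2S,3S)-5,7-dihydroxy-2,3-dimethyl-6-(3-methylbut-2-en-1-yl)-4-oxochroman-8-yl]butyl]-2,2-dimethyl-1,3-dioxane-4,6-dione | CCC[C@@H](C1C(=O)OC(C)(C)OC1=O)c1c(O)c(CC=C(C)C)c(O)c2c1O[C@@H](C)[C@H](C)C2=O | intermediate
21 | lactone acid: 9-carboxylic acid of 22 (C9 unassigned) | CCC[C@H]1C(C(=O)O)C(=O)Oc2c(CC=C(C)C)c(O)c3c(c21)O[C@@H](C)[C@H](C)C3=O | intermediate
22 | (2S,3S,10S)-5-hydroxy-2,3-dimethyl-6-(3-methylbut-2-en-1-yl)-10-propyl-2,3,9,10-tetrahydro-4H,8H-pyrano[2,3-f]chromene-4,8-dione (chromanone 15 with O7 and C8 bridged by CO–CH2–CH(propyl)) | CCC[C@H]1CC(=O)Oc2c(CC=C(C)C)c(O)c3c(c21)O[C@@H](C)[C@H](C)C3=O | intermediate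
23 | methyl (3S)-3-[(2S,3S)-5,7-dihydroxy-2,3-dimethyl-6-(3-methylbut-2-en-1-yl)-4-oxochroman-8-yl]hexanoate (CNP0068017.3) | CCC[C@@H](CC(=O)OC)c1c(O)c(CC=C(C)C)c(O)c2c1O[C@@H](C)[C@H](C)C2=O | target

**Count and risks**

Total steps: 11. Longest linear sequence: 11 steps (1 to 23); prenol, acetaldehyde, butanal and Meldrum's acid enter as bought reagents.

Most likely to fail, riskiest first:

Step 10. The catalyst may not discriminate the two faces of this hexasubstituted, push–pull methide well enough. The methide may also drain away by 1,5-hydrogen shift to the 8-(but-1-enyl)phenol, or the addition may reverse before the lactone closes. The fallback sets out from 15 and gives up catalyst control in favour of diastereomer separation, which is possible because C2 and C3 are already fixed. Phenol 15, butanal 16 and Meldrum's acid 18 are condensed in one pot (L-proline cat., MeCN, rt to 50 °C, then toluene, 85 °C), the known three-component route from phloroglucinols to 4-substituted 3,4-dihydrocoumarins. Knoevenagel condensation gives 5-butylidene-2,2-dimethyl-1,3-dioxane-4,6-dione F1, to which C8 of 15 adds in a Friedel–Crafts-type Michael reaction without a free methide being formed. This gives adduct 20 together with its (1R)-butyl epimer F2. Lactonisation and decarboxylation then run through 21 and its (10R) epimer, the epimeric lactone acid F3, to 22 and its (10R) epimer, the epimeric lactone F4. These two lactones are diastereomers and should be separable by chromatography; the route is rejoined at 22.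

Step 9. The sulfinic acid may promote cyclisation of the prenyl group onto a flanking phenol. Butanal may also be arylated twice, or the product may lose sulfinate prematurely and oligomerise. The fallback sets out from 15 and works on the basic side. A Betti (phenolic Mannich) condensation of 15 with butanal 16 and morpholine (EtOH, rt to 50 °C) gives the Mannich base (2S,3S)-5,7-dihydroxy-2,3-dimethyl-6-(3-methylbut-2-en-1-yl)-8-[1-(morpholin-4-yl)butyl]chroman-4-one F5. The amine is then exchanged for sulfinate by elimination–addition (sodium p-toluenesulfinate, AcOH, aq EtOH, 50 °C), which returns to the route at 17.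

Step 5. Enolisation of the di-ortho-substituted aryl ketone by the bulky boron triflate may be slow, the Lewis acid may strip a MOM or silyl ether, or the aldehyde face selectivity may be low. The fallback sets out from 8 and builds the ring by an enantioselective intramolecular oxa-Michael addition instead.
- LiN(i-Pr)2 and acetaldehyde (THF, −78 °C) give the racemic aldol 1-[6-(tert-butyldimethylsilyloxy)-2,4-bis(methoxymethoxy)-3-(3-methylbut-2-en-1-yl)phenyl]-3-hydroxy-2-methylbutan-1-one F6.
- MsCl and Et3N give its mesylate, the 3-methanesulfonyloxy ketone F7.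
- DBU eliminates this to the (E)-enone, the silyl-protected tigloyl ketone F8.
- HF·pyridine (THF, 0 °C, no phenoxide formed) frees the ortho-tigloylphenol (E)-1-[6-hydroxy-2,4-bis(methoxymethoxy)-3-(3-methylbut-2-en-1-yl)phenyl]-2-methylbut-2-en-1-one F9.
- Quinidine or quinine (10 mol %, chlorobenzene, rt; whichever alkaloid leads to the 2S series) should then close the ring with control of C2, giving mainly the cis chromanone (2S,3R)-5,7-bis(methoxymethoxy)-2,3-dimethyl-6-(3-methylbut-2-en-1-yl)chroman-4-one F10.
- Equilibration at C3 (MgI2 with a tertiary amine, rt) converts it to the trans isomer and rejoins the route at 14.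

**Further compounds**

F1 | step 10 | 5-butylidene-2,2-dimethyl-1,3-dioxane-4,6-dione | CCCC=C1C(=O)OC(C)(C)OC1=O
F2 | step 10 | (1R)-butyl epimer of adduct 20 | CCC[C@H](C1C(=O)OC(C)(C)OC1=O)c1c(O)c(CC=C(C)C)c(O)c2c1O[C@@H](C)[C@H](C)C2=O
F3 | step 10 | (10R) epimer of lactone acid 21 | CCC[C@@H]1C(C(=O)O)C(=O)Oc2c(CC=C(C)C)c(O)c3c(c21)O[C@@H](C)[C@H](C)C3=O
F4 | step 10 | (10R) epimer of lactone 22 | CCC[C@@H]1CC(=O)Oc2c(CC=C(C)C)c(O)c3c(c21)O[C@@H](C)[C@H](C)C3=O
F5 | step 9 | (2S,3S)-5,7-dihydroxy-2,3-dimethyl-6-(3-methylbut-2-en-1-yl)-8-[1-(morpholin-4-yl)butyl]chroman-4-one | CCCC(N1CCOCC1)c1c(O)c(CC=C(C)C)c(O)c2c1O[C@@H](C)[C@H](C)C2=O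
F6 | step 5 | racemic aldol 1-[6-(tert-butyldimethylsilyloxy)-2,4-bis(methoxymethoxy)-3-(3-methylbut-2-en-1-yl)phenyl]-3-hydroxy-2-methylbutan-1-one | CC(O)C(C)C(=O)c1c(O[Si](C)(C)C(C)(C)C)cc(OCOC)c(CC=C(C)C)c1OCOC
F7 | step 5 | mesylate of F6 | CC(OS(C)(=O)=O)C(C)C(=O)c1c(O[Si](C)(C)C(C)(C)C)cc(OCOC)c(CC=C(C)C)c1OCOC
F8 | step 5 | (E)-1-[6-(tert-butyldimethylsilyloxy)-2,4-bis(methoxymethoxy)-3-(3-methylbut-2-en-1-yl)phenyl]-2-methylbut-2-en-1-one | C/C=C(\C)C(=O)c1c(O[Si](C)(C)C(C)(C)C)cc(OCOC)c(CC=C(C)C)c1OCOC
F9 | step 5 | (E)-1-[6-hydroxy-2,4-bis(methoxymethoxy)-3-(3-methylbut-2-en-1-yl)phenyl]-2-methylbut-2-en-1-one | C/C=C(\C)C(=O)c1c(O)cc(OCOC)c(CC=C(C)C)c1OCOC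
F10 | step 5 | (2S,3R)-5,7-bis(methoxymethoxy)-2,3-dimethyl-6-(3-methylbut-2-en-1-yl)chroman-4-one (cis) | O=C1c2c(OCOC)c(CC=C(C)C)c(OCOC)cc2O[C@@H](C)[C@H]1C
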